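The 1,2-dioxane ring is dissected into a C6–O–O unit and a C3–C4–C5 unit (numbering: C1 lactone carbonyl, C3 peroxy methine, C4 lactone-oxygen carbon, C5 ring CH2, C6 peroxy quaternary carbon). C6 is treated as a latent peroxycarbenium ion (a ketone α-methoxy hydroperoxide); C3 and C4 are β and γ to C1, so the partner is (E)-4-methylpenta-2,4-dienal. In one flask the hydroperoxide adds to C3 under iminium catalysis (O–C3 bond, sets C3); Me3SiOTf then ionises the peroxyketal, the isopropenyl terminus C5 attacks C6 (C5–C6 bond) and the C4 cation is captured by the aldehyde oxygen. The cis-fused dioxane–lactol ether emerges with C3, C4 and C6 set.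

Key step: step 6

Remark: the target SMILES corresponds to (3S,4S,6R) in this numbering; the perketal carbon of 9 and 13 and the acetal carbon C1 of 14 and 15 are carried as mixtures because both centers are erased later.

Step 1
Reactants: 1 dec-9-enoic acid
Product: 3 undec-10-en-2-one, via dilithium gem-diolate 2 (not isolated)
Conditions: MeLi (2.2 equiv), Et2O, 0 °C to rt; then aq. HCl, 0 °C
Reagents that add atoms: methyllithium, [Li]C
Why: the second equivalent of MeLi adds to the lithium carboxylate to give a dilithium gem-diolate that cannot add again and releases the methyl ketone only on acidic work-up (organolithium–carboxylate ketone synthesis).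

Step 2
Reactants: 3 undec-10-en-2-one
Product: 4 10,10-dimethoxyundec-1-ene
Conditions: HC(OMe)3, MeOH, p-TsOH (cat.), rt
Reagents that add atoms: trimethyl orthoformate, COC(OC)OC
Why: acid-catalysed ketalisation driven by the orthoformate as water scavenger should mask the ketone before hydroboration; no stereocenter is formed.

Step 3
Reactants: 4 10,10-dimethoxyundec-1-ene; 5 9-BBN; 6 (4-bromophenoxy)triisopropylsilane
Product: 8 [4-(10,10-dimethoxyundecyl)phenoxy]triisopropylsilane, via B-alkyl-9-BBN borane 7 (not isolated)
Conditions: 9-BBN, THF, 0 °C to rt; then 6, Pd(dppf)Cl2 (3 mol %), aq. K3PO4, DMF, 60 °C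
Reagents that add atoms: none
Why: 9-BBN hydroborates the terminal alkene at the terminal carbon without touching the ketal, and the resulting B-alkyl borane should couple with the aryl bromide under aqueous phosphate, which the aryl TIPS ether tolerates (B-alkyl Suzuki–Miyaura coupling).

Step 4
Reactants: 8 [4-(10,10-dimethoxyundecyl)phenoxy]triisopropylsilane
Product: 9 [4-(10-hydroperoxy-10-methoxyundecyl)phenoxy]triisopropylsilane (racemic at C10)
Conditions: H2O2 (anhydrous, in Et2O, 2 equiv), camphorsulfonic acid (cat.), Et2O, 0 °C
Reagents that add atoms: hydrogen peroxide, OO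
Why: acid-catalysed perhydrolysis of the ketal exchanges one methoxy group for a hydroperoxy group via the methoxycarbenium ion, and the product should survive because a perketal ionises more slowly than a ketal; the new center is racemic and is ionised again in step 6.

Step 5
Reactants: 10 methacrolein; 11 (triphenylphosphoranylidene)acetaldehyde
Product: 12 (2E)-4-methylpenta-2,4-dienal
Conditions: toluene, 80 °C, excess 10; distillation
Reagents that add atoms: none
Why: Wittig olefination with the formyl-stabilised ylide should give the (E)-dienal, and excess methacrolein suppresses a second homologation.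

Step 6
Reactants: 9 [4-(10-hydroperoxy-10-methoxyundecyl)phenoxy]triisopropylsilane; 12 (2E)-4-methylpenta-2,4-dienal
Product: 14 (3S,4S,6R)-1-deoxo-1-methoxyplakortolide F triisopropylsilyl ether (both C1 anomers), via (3S)-peroxy aldehyde 13 (not isolated)
Conditions: (S)-2-{bis[3,5-bis(trifluoromethyl)phenyl](trimethylsilyloxy)methyl}pyrrolidine (10 mol %), PhCO2H (10 mol %), toluene, 0 °C; then CH2Cl2, Me3SiOTf (0.5 equiv), −78 °C
Reagents that add atoms: none
Why: Proposed new method: the amine forms an iminium ion of 12 whose Re face at C3 is blocked by the diaryl(silyloxy)methyl group, so the hydroperoxide oxygen of 9 adds to C3 from the Si face (oxa-Michael addition, the known organocatalytic peroxidation of enals) and should give 13 with (S)-C3; Me3SiOTf then ionises the peroxyketal to a peroxycarbenium ion, the isopropenyl CH2 (C5) attacks C6, the tertiary C4 cation is captured by the aldehyde oxygen, and the resulting oxocarbenium ion takes methoxide back from MeOSiMe3, which regenerates the promoter. The closest known reaction types are the Lewis acid-mediated additions and annulations of peroxycarbenium ions from monoperoxyketals with alkenes and allylsilanes and Prins cyclisations terminated by an internal oxygen nucleophile; untested is their merger with carbonyl-oxygen termination on a β-peroxy aldehyde. The 1,2-dioxane ring closes by 6-endo attack of the C4=C5 alkene on the peroxycarbenium carbon C6 (Prins mode, both alkene carbons inside the ring), and the oxolane ring closes by attack of the carbonyl oxygen on the C4 cation to a five-membered oxocarbenium ion. C3 is controlled by the catalyst, C4 by the two-atom C2–C1 tether, which can deliver oxygen only cis to C2 (cis ring fusion), and C6 by 1,4-induction from C3 through a chair transition state in which the CH2CHO arm is axial (it escapes 1,2-allylic strain with the C4 methyl and reaches C4 anti to the forming C5–C6 bond) and the arylnonyl chain of the (E)-peroxycarbenium ion is equatorial, which places the chain cis to C2 and the two methyl groups cis, as in the target; C1 is formed as an anomer mixture that step 7 removes. The step needs 1,4- rather than 1,6-addition to the dienal (oxygen nucleophiles add at the β-carbon of such iminium ions), retention of the O–O bond rather than epoxide closure by the enamine (acid co-catalyst, low temperature, hindered tertiary perketal), ionisation of the ketal rather than activation of the aldehyde (acetals react far faster with Me3SiOTf) and facial selectivity at C6, the least secure element because methyl and chain differ little in size; the C6 epimer is a diastereomer and should be separable by chromatography of 14 or 16.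

Step 7
Reactants: 14 (3S,4S,6R)-1-deoxo-1-methoxyplakortolide F triisopropylsilyl ether
Product: 16 plakortolide F triisopropylsilyl ether, via lactol 15 (not isolated)
Conditions: CrO3, aq. H2SO4 (Jones reagent), acetone, 0 °C
Reagents that add atoms: water, O
Why: aqueous acid hydrolyses the methyl lactol ether and chromic acid oxidises the lactol to the γ-lactone (Jones oxidation), conditions that dialkyl peroxides and aryl silyl ethers should survive; both anomers converge and no stereocenter is touched.

Step 8
Reactants: 16 plakortolide F triisopropylsilyl ether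
Product: 17 plakortolide F
Conditions: Bu4NF, AcOH (1:1), THF, 0 °C
Reagents that add atoms: none
Why: fluoride cleaves the aryl Si–O bond (desilylation), and the acetic acid buffer should keep the medium from opening the β-peroxy lactone by base-induced retro-oxa-Michael or peroxide fragmentation.

Compound list
1 | dec-9-enoic acid | C=CCCCCCCCC(=O)O | starting material
2 | dilithium undec-10-ene-2,2-diolate (formed in the flask) | [Li+].[Li+].C=CCCCCCCCC(C)([O-])[O-] | intermediate
3 | undec-10-en-2-one | C=CCCCCCCCC(C)=O | intermediate
4 | 10,10-dimethoxyundec-1-ene | C=CCCCCCCCC(C)(OC)OC | intermediate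
5 | 9-borabicyclo[3.3.1]nonane (9-BBN) | [H]B1C2CCCC1CCC2 | starting material
6 | (4-bromophenoxy)triisopropylsilane | CC(C)[Si](Oc1ccc(Br)cc1)(C(C)C)C(C)C | starting material
7 | 9-(10,10-dimethoxyundecyl)-9-borabicyclo[3.3.1]nonane (formed in the flask) | COC(C)(OC)CCCCCCCCCB1C2CCCC1CCC2 | intermediate
8 | [4-(10,10-dimethoxyundecyl)phenoxy]triisopropylsilane | COC(C)(OC)CCCCCCCCCc1ccc(O[Si](C(C)C)(C(C)C)C(C)C)cc1 | intermediate
9 | [4-(10-hydroperoxy-10-methoxyundecyl)phenoxy]triisopropylsilane (racemic at C10) | COC(C)(OO)CCCCCCCCCc1ccc(O[Si](C(C)C)(C(C)C)C(C)C)cc1 | intermediate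
10 | methacrolein (2-methylprop-2-enal) | CC(=C)C=O | starting material
11 | (triphenylphosphoranylidene)acetaldehyde | O=CC=P(c1ccccc1)(c1ccccc1)c1ccccc1 | starting material
12 | (2E)-4-methylpenta-2,4-dienal | CC(=C)/C=C/C=O | intermediate
13 | (3S)-3-({2-methoxy-11-[4-(triisopropylsilyloxy)phenyl]undecan-2-yl}peroxy)-4-methylpent-4-enal (both configurations at the perketal carbon; formed in the flask) | COC(C)(CCCCCCCCCc1ccc(O[Si](C(C)C)(C(C)C)C(C)C)cc1)OO[C@@H](CC=O)C(C)=C | intermediate
14 | (3S,4S,6R)-1-deoxo-1-methoxyplakortolide F triisopropylsilyl ether: cis-fused 1,2-dioxane/2-methoxyoxolane, 4-methyl, 6-methyl, 6-{9-[4-(triisopropylsilyloxy)phenyl]nonyl}, both anomers at C1 | C[C@@]1(CCCCCCCCCc2ccc(O[Si](C(C)C)(C(C)C)C(C)C)cc2)C[C@]2(C)OC(OC)C[C@@H]2OO1 | intermediate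
15 | (3S,4S,6R)-lactol corresponding to 14 (1-hydroxy in place of 1-methoxy; formed in the flask) | C[C@@]1(CCCCCCCCCc2ccc(O[Si](C(C)C)(C(C)C)C(C)C)cc2)C[C@]2(C)OC(O)C[C@@H]2OO1 | intermediate
16 | (3S,4S,6R)-plakortolide F triisopropylsilyl ether | C[C@@]1(CCCCCCCCCc2ccc(O[Si](C(C)C)(C(C)C)C(C)C)cc2)C[C@]2(C)OC(=O)C[C@@H]2OO1 | intermediate
17 | plakortolide F, (3S,4S,6R) | C[C@@]1(CCCCCCCCCc2ccc(O)cc2)C[C@]2(C)OC(=O)C[C@@H]2OO1 | target

Total step count: 8 steps.
Longest linear sequence: 7 steps (steps 1, 2, 3, 4, 6, 7, 8, from dec-9-enoic acid).

Steps most likely to fail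

Step 6. After the C5–C6 bond has formed, the tertiary C4 cation may lose a proton or fragment through the neighbouring peroxide instead of closing onto the aldehyde oxygen, and discrimination of the two faces of the peroxycarbenium ion at C6 may be weak. The fallback uses known chemistry only, sets out from 9 and returns at 16. Dienal 12 is replaced by (2E)-4-[(trimethylsilyl)methyl]penta-2,4-dienal F1, which should be available by Heck coupling of (2-bromoallyl)trimethylsilane with acrolein (Pd(OAc)2, Bu4NCl, NaHCO3, DMF). Organocatalytic peroxidation of F1 with 9 under the first-stage conditions of step 6 should give the (3S)-peroxy aldehyde F2, which is isolated. Me3SiOTf in CH2Cl2 at −78 °C then closes the dioxane by the established intramolecular addition of an allylsilane to a peroxycarbenium ion; the β-silyl cation collapses cleanly to the (3S,6R)-4-methylidene-1,2-dioxane aldehyde F3. The larger C4 substituent should also reinforce the axial preference of the C3 arm. Pinnick oxidation (NaClO2, NaH2PO4, 2-methyl-2-butene) gives the acid F4, and CF3CO2H in CH2Cl2 effects Markovnikov lactonisation onto the exocyclic methylene, necessarily cis, to give 16.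

Step 4. The exchange may run on to the geminal dihydroperoxide, or traces of water may hydrolyse the ketal back to the ketone, so that 9 is obtained only in mixtures. The fallback sets out from 8 and returns at 9 by an ozonolysis route. The ketal is hydrolysed (pyridinium p-toluenesulfonate, aqueous acetone) to 11-[4-(triisopropylsilyloxy)phenyl]undecan-2-one F5. Wittig reaction with Ph3P=CHOMe (from (methoxymethyl)triphenylphosphonium chloride and KOtBu) gives the methyl enol ether F6 as an E/Z mixture. Ozonolysis of F6 in MeOH–CH2Cl2 at −78 °C with a limited amount of ozone cleaves the electron-rich enol ether to methyl formate and the ketone O-oxide, which methanol traps as 9.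

Step 7. Chromic acid may over-oxidise the electron-rich aryl silyl ether, or the strong aqueous acid may ionise the tertiary C6–O bond of the peroxide. The fallback moves the oxidation ahead of ring formation; it sets out from 13 and returns at 16. Step 6 is stopped after its first stage and crude 13 is oxidised under Pinnick conditions (NaClO2, NaH2PO4, 2-methyl-2-butene, t-BuOH–H2O) to the (3S)-peroxy acid F7. Me3SiOTf in CH2Cl2 at −78 °C then triggers the same peroxycarbenium cyclisation with the carboxylic acid as internal nucleophile for the C4 cation, which should give lactone 16 directly without a lactol ether.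

Further compounds
F1 | step 6 | (2E)-4-[(trimethylsilyl)methyl]penta-2,4-dienal | C[Si](C)(C)CC(=C)/C=C/C=O
F2 | step 6 | (3S)-3-({2-methoxy-11-[4-(triisopropylsilyloxy)phenyl]undecan-2-yl}peroxy)-4-[(trimethylsilyl)methyl]pent-4-enal | COC(C)(CCCCCCCCCc1ccc(O[Si](C(C)C)(C(C)C)C(C)C)cc1)OO[C@@H](CC=O)C(=C)C[Si](C)(C)C
F3 | step 6 | (3S,6R)-4-methylidene-1,2-dioxane aldehyde (plakortolide numbering: 3-CH2CHO, 6-methyl, 6-{9-[4-(triisopropylsilyloxy)phenyl]nonyl}) | C[C@@]1(CCCCCCCCCc2ccc(O[Si](C(C)C)(C(C)C)C(C)C)cc2)CC(=C)[C@H](CC=O)OO1
F4 | step 6 | (3S,6R)-4-methylidene-1,2-dioxane acetic acid corresponding to F3 | C[C@@]1(CCCCCCCCCc2ccc(O[Si](C(C)C)(C(C)C)C(C)C)cc2)CC(=C)[C@H](CC(=O)O)OO1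
F5 | step 4 | 11-[4-(triisopropylsilyloxy)phenyl]undecan-2-one | CC(=O)CCCCCCCCCc1ccc(O[Si](C(C)C)(C(C)C)C(C)C)cc1
F6 | step 4 | {4-[11-methoxy-10-methylundec-10-enyl]phenoxy}triisopropylsilane (E/Z mixture) | COC=C(C)CCCCCCCCCc1ccc(O[Si](C(C)C)(C(C)C)C(C)C)cc1
F7 | step 7 | (3S)-3-({2-methoxy-11-[4-(triisopropylsilyloxy)phenyl]undecan-2-yl}peroxy)-4-methylpent-4-enoic acid | COC(C)(CCCCCCCCCc1ccc(O[Si](C(C)C)(C(C)C)C(C)C)cc1)OO[C@@H](CC(=O)O)C(C)=C
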